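**Strategy.** Ring B (C5–C10, eudesmane numbering) is read as the six-membered ring of a [4+2] adduct: C9–C10 is the two-carbon unit, C5–C6–C7–C8 the four-carbon unit, and C1–C4 of ring A, with the C3=C4 olefin and C15 already in place, is the tether. One catalytic asymmetric intramolecular Diels–Alder reaction of an acyclic tetraenal therefore forms C8–C9 and C5–C10, closes both rings and sets C5 and C10. The precursor carries C7 as a silyl enol ether (diene activation, later the handle for the acrylate) and C14 as a formyl group on the dienophile (activation and catalyst binding site, later reduced to the angular methyl).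

Key step: step 7

Numbering: eudesmane numbers are used throughout (ring A = C1–C5 and C10; ring B = C5–C10; C14 on C10; C15 on C4; C11–C13 on C7); α is the face of H-5, β the face of C14.

Assumption: the (S)-configured oxazaborolidinium catalyst is taken to deliver the 5α-H/10β-formyl enantiomer in step 7; should the first adduct prove antipodal, the equally available (R)-catalyst is used.

**Step 1**
Reactants: 1 cyclopentene
Product: 3 5,5-dimethoxypentanal, via methoxy hydroperoxide 2 (not isolated)
Conditions: O3, CH2Cl2/MeOH, −78 °C; TsOH, rt; NaHCO3; Me2S, rt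
Reagents that add atoms: ozone, [O-][O+]=O; methanol, CO
Why: Unsymmetrical (Schreiber) ozonolysis: methanol traps the carbonyl oxide as the α-methoxy hydroperoxide, TsOH acetalises the free aldehyde end, and Me2S then reduces the hydroperoxide end to the aldehyde, so the two termini of the C5 chain (future C3 and C14) come out differentiated.

**Step 2**
Reactants: 3 5,5-dimethoxypentanal; 4 methyl 2-(triphenyl-λ5-phosphanylidene)acetate
Product: 6 methyl (2Z)-2-bromo-7,7-dimethoxyhept-2-enoate, via bromo ylide 5 (not isolated)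
Conditions: NBS, CH2Cl2, −20 °C; then 3, rt
Reagents that add atoms: N-bromosuccinimide, O=C1CCC(=O)N1Br
Why: C-Bromination of the stabilised ylide and Wittig olefination with the α-bromo ylide should give the (Z)-bromoenoate (Br cis to the chain), which fixes the later cis relationship of C2 and C5 across C3=C4.

**Step 3**
Reactants: 6 methyl (2Z)-2-bromo-7,7-dimethoxyhept-2-enoate; 7 but-3-en-2-one
Product: 8 methyl (2E)-7,7-dimethoxy-2-[(1E)-3-oxobut-1-en-1-yl]hept-2-enoate
Conditions: Pd(OAc)2 (5 mol%), P(o-tol)3, NaHCO3, Bu4NCl, DMF, 60 °C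
Reagents that add atoms: none
Why: Mizoroki–Heck coupling under Jeffery conditions: oxidative addition of the vinyl bromide with retention, syn insertion of the enone and syn β-hydride elimination should give the (E)-enone, so both the C3=C4 geometry and the (E)-C5=C6 geometry needed for the cycloaddition are secured.

**Step 4**
Reactants: 8 methyl (2E)-7,7-dimethoxy-2-[(1E)-3-oxobut-1-en-1-yl]hept-2-enoate
Product: 9 methyl (2E)-7-oxo-2-[(1E)-3-oxobut-1-en-1-yl]hept-2-enoate
Conditions: TsOH·H2O (cat.), acetone/H2O, rt
Reagents that add atoms: water, O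
Why: Acid-catalysed acetal hydrolysis unmasks the aldehyde (future C14) without touching the dienone ester.

**Step 5**
Reactants: 9 methyl (2E)-7-oxo-2-[(1E)-3-oxobut-1-en-1-yl]hept-2-enoate
Product: 11 methyl (2E)-6-formyl-2-[(1E)-3-oxobut-1-en-1-yl]hepta-2,6-dienoate, via Mannich base 10 (not isolated)
Conditions: CH2=NMe2+ I− (excess), Et3N, CH2Cl2, rt
Reagents that add atoms: dimethylmethylideneammonium iodide, C=[N+](C)C.[I-]
Why: Eschenmoser α-methylenation (Mannich reaction of the aldehyde, then β-elimination of dimethylamine) should give the non-enolisable 2-alkylacrolein, i.e. the dienophile C9=C10 with C14 as its activating formyl group; excess iminium salt scavenges the liberated secondary amine.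

**Step 6**
Reactants: 11 methyl (2E)-6-formyl-2-[(1E)-3-oxobut-1-en-1-yl]hepta-2,6-dienoate
Product: 12 methyl (2E)-6-formyl-2-{(1E)-3-[tri(propan-2-yl)silyloxy]buta-1,3-dien-1-yl}hepta-2,6-dienoate
Conditions: iPr3SiOTf, Et3N, CH2Cl2, −78 °C; cold NaHCO3 work-up, used at once
Reagents that add atoms: tri(propan-2-yl)silyl trifluoromethanesulfonate, CC(C)[Si](C(C)C)(C(C)C)OS(=O)(=O)C(F)(F)F
Why: Soft enolisation of the methyl ketone, the only enolisable carbonyl left, should give the 2-silyloxy-1,3-diene C5=C6–C7(OSi)=C8 regiospecifically with the (E)-C5=C6 geometry untouched.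

**Step 7**
Reactants: 12 methyl (2E)-6-formyl-2-{(1E)-3-[tri(propan-2-yl)silyloxy]buta-1,3-dien-1-yl}hepta-2,6-dienoate
Product: 13 methyl 14-oxo-7-[tri(propan-2-yl)silyloxy]-11,12,13-trinor-5αH-eudesma-3,6-dien-15-oate (trans-fused; 10β-formyl)
Conditions: (S)-o-tolyl-CBS-oxazaborolidine (20 mol%) activated with Tf2NH (18 mol%), CH2Cl2 (0.01 M), −78 °C; Et3N quench
Reagents that add atoms: none
Why: The cationic oxazaborolidine binds the formyl oxygen of the 2-alkylacrolein unit and lowers its LUMO, and the 2-silyloxydiene adds across C9=C10 in a concerted but asynchronous normal-demand [4+2] cycloaddition (intramolecular Diels–Alder reaction of a 1,7,9-decatriene) in which the C8–C9 bond leads and the C5–C10 bond follows. The closest known reactions are the oxazaborolidinium-catalysed enantioselective Diels–Alder reactions of 2-substituted acroleins with 2-silyloxydienes and the catalysed intramolecular Diels–Alder reactions of trienals. Ring B closes as the six-membered cycloadduct ring through both new bonds, and ring A closes through C5–C10 alone, the four-atom chain C1–C2–C3=C4 acting as tether in an extended (tether-exo) half-chair. C5 and C10 are created together: their trans relationship (5α-H, 10β-CHO) follows from the transition state with the complexed formyl group endo and the tether exo, and their absolute configuration from the catalyst, which blocks one face of the bound enal. The step needs regioselectivity, which the tether enforces and the matched polarity (nucleophilic C8, electrophilic C9) reinforces, and trans selectivity, for which the endo preference of the Lewis-acid-bound formyl group and the rigid cis-C3=C4 unit, which disfavours the folded tether-endo geometry, are relied on. Low temperature and high dilution should keep uncatalysed background cyclisation and intermolecular Mukaiyama-type reactions negligible.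

**Step 8**
Reactants: 13 methyl 14-oxo-7-[tri(propan-2-yl)silyloxy]-11,12,13-trinor-5αH-eudesma-3,6-dien-15-oate
Product: 15 7-[tri(propan-2-yl)silyloxy]-11,12,13-trinor-5αH-eudesma-3,6-dien-15-ol, via tosylhydrazone 14 (not isolated)
Conditions: TsNHNH2, THF, 4 Å MS, rt; then LiAlH4 (excess), THF, −20 °C to reflux
Reagents that add atoms: none
Why: The aldehyde tosylhydrazone has no α-hydrogen and should be reduced by LiAlH4 to the angular methyl group (Caglioti reduction: hydride addition, loss of sulfinate and N2), while the same reagent reduces the enoate 1,2 to the C15 allylic alcohol; the silyl enol ether masks the C7 carbonyl throughout.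

**Step 9**
Reactants: 15 7-[tri(propan-2-yl)silyloxy]-11,12,13-trinor-5αH-eudesma-3,6-dien-15-ol
Product: 16 15-hydroxy-11,12,13-trinor-5αH-eudesm-3-en-7-one
Conditions: Bu4NF, AcOH, THF, 0 °C
Reagents that add atoms: none
Why: Fluoride cleavage of the silyl enol ether and protonation of the enolate should release the C7 ketone; neither stereocentre is enolisable.

**Step 10**
Reactants: 16 15-hydroxy-11,12,13-trinor-5αH-eudesm-3-en-7-one; 17 methyl 2-(dimethoxyphosphoryl)acetate
Product: 18 methyl 15-hydroxy-13-nor-5αH-eudesma-3,7(11)-dien-12-oate (E/Z mixture)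
Conditions: NaH (excess), THF, 0 °C to reflux
Reagents that add atoms: none
Why: Horner–Wadsworth–Emmons olefination of the unhindered cyclohexanone installs C11 and C12; the alkene geometry is of no consequence because both isomers converge in the next step.

**Step 11**
Reactants: 18 methyl 15-hydroxy-13-nor-5αH-eudesma-3,7(11)-dien-12-oate
Product: 19 methyl 15-hydroxy-13-nor-5αH,7αH-eudesm-3-en-12-oate
Conditions: Mg turnings, MeOH, 0 °C to rt
Reagents that add atoms: none
Why: Dissolving-metal conjugate reduction of the enoate: protonation at C7 should occur from the axial (α) direction, as is usual for small reagents on cyclohexylidene systems, placing the side chain equatorial (7β, also the more stable isomer) from either alkene isomer; the isolated olefin and the alcohol are inert.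

**Step 12**
Reactants: 19 methyl 15-hydroxy-13-nor-5αH,7αH-eudesm-3-en-12-oate
Product: 22 methyl 15-hydroxy-5αH,7αH-eudesma-3,11(13)-dien-12-oate, via Mannich base 20 (not isolated), via ammonium iodide 21 (not isolated)
Conditions: LiN(iPr)2 (2.3 equiv), THF, −78 °C; CH2=NMe2+ I−; then MeI, MeOH; DBU, CH2Cl2, rt
Reagents that add atoms: dimethylmethylideneammonium iodide, C=[N+](C)C.[I-]
Why: Eschenmoser methylenation of an ester (alkoxide/enolate dianion, Mannich reaction, N-methylation, E1cB elimination) should give the α-methylene ester; C7 is not enolisable and keeps its configuration.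

**Step 13**
Reactants: 23 4-[tert-butyl(dimethyl)silyloxy]benzaldehyde; 24 ethyl 2-(diphenoxyphosphoryl)acetate
Product: 25 ethyl (2Z)-3-{4-[tert-butyl(dimethyl)silyloxy]phenyl}prop-2-enoate
Conditions: NaH, THF, −78 °C to 0 °C
Reagents that add atoms: none
Why: Ando variant of the Horner–Wadsworth–Emmons reaction: the diaryl phosphonate should give the (Z)-cinnamate under kinetic control.

**Step 14**
Reactants: 25 ethyl (2Z)-3-{4-[tert-butyl(dimethyl)silyloxy]phenyl}prop-2-enoate
Product: 26 (2Z)-3-(4-hydroxyphenyl)prop-2-enoic acid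
Conditions: LiOH, THF/MeOH/H2O, rt, dark; then HCl to pH 3
Reagents that add atoms: lithium hydroxide, [Li+].[OH-]
Why: Saponification of the ethyl ester with concurrent hydroxide cleavage of the aryl silyl ether should give the (Z)-acid, the Z-olefin being stable to aqueous base in the dark.

**Step 15**
Reactants: 22 methyl 15-hydroxy-5αH,7αH-eudesma-3,11(13)-dien-12-oate; 26 (2Z)-3-(4-hydroxyphenyl)prop-2-enoic acid
Product: 27 methyl (5R,7R,10R)-15-{[(2Z)-3-(4-hydroxyphenyl)prop-2-enoyl]oxy}eudesma-3,11(13)-dien-12-oate
Conditions: PPh3, DIAD (premixed), THF, 0 °C, dark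
Reagents that add atoms: none
Why: Mitsunobu esterification: the primary allylic alkoxyphosphonium ion is displaced SN2 by the carboxylate, which is far more acidic than the phenol and should therefore react chemoselectively, under neutral conditions that leave the Z-olefin and the acrylate untouched.

**Compound list**

1 | cyclopentene | C1=CCCC1 | starting material
2 | 1-hydroperoxy-1,5,5-trimethoxypentane | COC(OC)CCCC(OC)OO | intermediate
3 | 5,5-dimethoxypentanal | COC(OC)CCCC=O | intermediate
4 | methyl 2-(triphenyl-λ5-phosphanylidene)acetate | COC(=O)C=P(c1ccccc1)(c1ccccc1)c1ccccc1 | starting material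
5 | methyl 2-bromo-2-(triphenyl-λ5-phosphanylidene)acetate | COC(=O)C(Br)=P(c1ccccc1)(c1ccccc1)c1ccccc1 | intermediate
6 | methyl (2Z)-2-bromo-7,7-dimethoxyhept-2-enoate | COC(OC)CCC/C=C(\Br)C(=O)OC | intermediate
7 | but-3-en-2-one | CC(=O)C=C | starting material
8 | methyl (2E)-7,7-dimethoxy-2-[(1E)-3-oxobut-1-en-1-yl]hept-2-enoate | COC(OC)CCC/C=C(\C=C\C(C)=O)C(=O)OC | intermediate
9 | methyl (2E)-7-oxo-2-[(1E)-3-oxobut-1-en-1-yl]hept-2-enoate | O=CCCC/C=C(\C=C\C(C)=O)C(=O)OC | intermediate
10 | methyl (2E)-6-[(dimethylamino)methyl]-7-oxo-2-[(1E)-3-oxobut-1-en-1-yl]hept-2-enoate | O=CC(CN(C)C)CC/C=C(\C=C\C(C)=O)C(=O)OC | intermediate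
11 | methyl (2E)-6-formyl-2-[(1E)-3-oxobut-1-en-1-yl]hepta-2,6-dienoate | C=C(C=O)CC/C=C(\C=C\C(C)=O)C(=O)OC | intermediate
12 | methyl (2E)-6-formyl-2-{(1E)-3-[tri(propan-2-yl)silyloxy]buta-1,3-dien-1-yl}hepta-2,6-dienoate | C=C(C=O)CC/C=C(\C=C\C(=C)O[Si](C(C)C)(C(C)C)C(C)C)C(=O)OC | intermediate
13 | methyl 14-oxo-7-[tri(propan-2-yl)silyloxy]-11,12,13-trinor-5αH-eudesma-3,6-dien-15-oate (= methyl 4a-formyl-7-silyloxy-3,4,4a,5,6,8a-hexahydronaphthalene-1-carboxylate; trans-fused; 10β-formyl) | CC(C)[Si](C(C)C)(C(C)C)OC=1CC[C@@]2(C=O)CCC=C(C(=O)OC)[C@@H]2C=1 | intermediate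
14 | N-tosylhydrazone of 13 at C14 | CC(C)[Si](C(C)C)(C(C)C)OC=1CC[C@@]2(C=NNS(=O)(=O)c3ccc(C)cc3)CCC=C(C(=O)OC)[C@@H]2C=1 | intermediate
15 | 7-[tri(propan-2-yl)silyloxy]-11,12,13-trinor-5αH-eudesma-3,6-dien-15-ol (10β-methyl) | CC(C)[Si](C(C)C)(C(C)C)OC=1CC[C@@]2(C)CCC=C(CO)[C@@H]2C=1 | intermediate
16 | 15-hydroxy-11,12,13-trinor-5αH-eudesm-3-en-7-one | O=C1CC[C@@]2(C)CCC=C(CO)[C@@H]2C1 | intermediate
17 | methyl 2-(dimethoxyphosphoryl)acetate | COC(=O)CP(=O)(OC)OC | starting material
18 | methyl 15-hydroxy-13-nor-5αH-eudesma-3,7(11)-dien-12-oate (E/Z mixture) | COC(=O)C=C1CC[C@@]2(C)CCC=C(CO)[C@@H]2C1 | intermediate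
19 | methyl 15-hydroxy-13-nor-5αH,7αH-eudesm-3-en-12-oate | COC(=O)C[C@@H]1CC[C@@]2(C)CCC=C(CO)[C@@H]2C1 | intermediate
20 | methyl 13-(dimethylamino)-15-hydroxy-5αH,7αH-eudesm-3-en-12-oate (C11 epimers) | COC(=O)C(CN(C)C)[C@@H]1CC[C@@]2(C)CCC=C(CO)[C@@H]2C1 | intermediate
21 | methyl 15-hydroxy-13-(trimethylammonio)-5αH,7αH-eudesm-3-en-12-oate iodide | COC(=O)C(C[N+](C)(C)C)[C@@H]1CC[C@@]2(C)CCC=C(CO)[C@@H]2C1.[I-] | intermediate
22 | methyl 15-hydroxy-5αH,7αH-eudesma-3,11(13)-dien-12-oate | C=C(C(=O)OC)[C@@H]1CC[C@@]2(C)CCC=C(CO)[C@@H]2C1 | intermediate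
23 | 4-[tert-butyl(dimethyl)silyloxy]benzaldehyde | CC(C)(C)[Si](C)(C)Oc1ccc(C=O)cc1 | starting material
24 | ethyl 2-(diphenoxyphosphoryl)acetate | CCOC(=O)CP(=O)(Oc1ccccc1)Oc1ccccc1 | starting material
25 | ethyl (2Z)-3-{4-[tert-butyl(dimethyl)silyloxy]phenyl}prop-2-enoate | CCOC(=O)/C=C\c1ccc(O[Si](C)(C)C(C)(C)C)cc1 | intermediate
26 | (2Z)-3-(4-hydroxyphenyl)prop-2-enoic acid | OC(=O)/C=C\c1ccc(O)cc1 | intermediate
27 | methyl (5R,7R,10R)-15-{[(2Z)-3-(4-hydroxyphenyl)prop-2-enoyl]oxy}eudesma-3,11(13)-dien-12-oate | C=C(C(=O)OC)[C@@H]1CC[C@@]2(C)CCC=C(COC(=O)/C=C\c3ccc(O)cc3)[C@@H]2C1 | target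

**Step count.** Total: 15 steps. Longest linear sequence: 13 steps (steps 1–12 and 15); steps 13–14 form the convergent acid branch.

**Steps most likely to fail**

1. Step 7. Enantiofacial control may be eroded by uncatalysed or adventitious-acid-catalysed background cyclisation of the well-matched siloxydiene/enal pair. The folded tether-endo transition state may also compete and give cis-fused material. Fallback: the source of enantiopurity is changed from catalysis to resolution. Compound 12 is cyclised with the achiral Lewis acid Me2AlCl (CH2Cl2, −78 °C), which should give the racemic trans-fused adduct, that is 13 together with its antipode ent-13 F1. The enantiomers are separated by preparative chromatography on a chiral stationary phase. The fallback sets out from 12 and comes back at 13.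

2. Step 8. Hydride transfer to the hindered neopentyl-type tosylhydrazone may stay incomplete, or conjugate reduction of the enoate may set in at the temperature the hydrazone needs. Fallback: radical deoxygenation in place of hydrazone reduction, setting out from 13. NaBH4 (MeOH, 0 °C) reduces only the aldehyde to the neopentyl alcohol F2. NaH, CS2 and MeI give the S-methyl xanthate F3. Bu3SnH/AIBN in refluxing toluene (Barton–McCombie) gives the angular-methyl ester F4. iBu2AlH (CH2Cl2, −78 °C) then reduces the ester, and the route is rejoined at 15.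

3. Step 11. Protonation at C7 may show poor facial selectivity, with equatorial delivery giving the 7α-side-chain epimer. Fallback: C7 is set under thermodynamic control through an enolisable aldehyde, setting out from 16. Wittig methoxymethylenation (Ph3P(CH2OMe)Cl, KN(SiMe3)2) gives the enol ether F5. Aqueous acid hydrolysis and K2CO3/MeOH equilibration give the equatorial 7β-carbaldehyde F6. Ohira–Bestmann homologation (dimethyl (1-diazo-2-oxopropyl)phosphonate, K2CO3, MeOH) gives the alkyne F7. Branched-selective methoxycarbonylation (Pd(OAc)2, 2-pyridyldiphenylphosphine, MsOH, CO, MeOH) then gives the acrylate, and the route is rejoined at 22.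

**Further compounds**

F1 | step 7 | ent-13, methyl 14-oxo-7-[tri(propan-2-yl)silyloxy]-11,12,13-trinor-5βH-eudesma-3,6-dien-15-oate with 10α-formyl (antipode of 13) | CC(C)[Si](C(C)C)(C(C)C)OC=1CC[C@]2(C=O)CCC=C(C(=O)OC)[C@H]2C=1
F2 | step 8 | methyl 14-hydroxy-7-[tri(propan-2-yl)silyloxy]-11,12,13-trinor-5αH-eudesma-3,6-dien-15-oate | CC(C)[Si](C(C)C)(C(C)C)OC=1CC[C@@]2(CO)CCC=C(C(=O)OC)[C@@H]2C=1
F3 | step 8 | O-C14 S-methyl xanthate of F2 | CC(C)[Si](C(C)C)(C(C)C)OC=1CC[C@@]2(COC(=S)SC)CCC=C(C(=O)OC)[C@@H]2C=1
F4 | step 8 | methyl 7-[tri(propan-2-yl)silyloxy]-11,12,13-trinor-5αH-eudesma-3,6-dien-15-oate | CC(C)[Si](C(C)C)(C(C)C)OC=1CC[C@@]2(C)CCC=C(C(=O)OC)[C@@H]2C=1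
F5 | step 11 | 7-(methoxymethylidene)-11,12,13-trinor-5αH-eudesm-3-en-15-ol (E/Z mixture) | COC=C1CC[C@@]2(C)CCC=C(CO)[C@@H]2C1
F6 | step 11 | 15-hydroxy-12,13-dinor-5αH,7αH-eudesm-3-en-11-al | O=C[C@@H]1CC[C@@]2(C)CCC=C(CO)[C@@H]2C1
F7 | step 11 | 7β-ethynyl-11,12,13-trinor-5αH,7αH-eudesm-3-en-15-ol | C#C[C@@H]1CC[C@@]2(C)CCC=C(CO)[C@@H]2C1
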